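**Analysis of the target**

The target 17 is a 20-membered diaryl ether cyclophane. Ring A is a phenol with C1–OH, C2–H, C3–chain, C4–H, C5–O(ether) and C6–H. Ring B has C1' on the ether oxygen, hydroxyls at C2' and C6', and the chain at C4'. Twelve methylenes join C3 to C4', so the large ring counts three atoms of ring A, the ether oxygen, four atoms of ring B and the twelve chain carbons. There is no stereocentre and no stereogenic double bond, and with a tether of this length no atropisomerism is expected. The sensitive groups are the three phenols; ring B is a 2-aryloxyresorcinol, electron-rich and prone to oxidation under basic aerobic conditions, so its hydroxyls are best kept masked until the end. The synthesis is hard for three reasons: the ether oxygen sits between two oxygenated ortho positions on ring B (hindered and electron-rich, poor for arylation), ring A carries three mutually meta substituents (a pattern electrophilic substitution does not give), and a large ring must be closed. The strategy rests on ring A: oxygen at C1, carbon chain at C3 and oxygen at C5 is the pattern left when a four-carbon unit C4–C5–C6–C1, oxygenated at C5 and doubly at C1, adds across a two-carbon unit C2–C3 that carries the chain on C3 and a removable ester on C2.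

**Retrosynthetic reasoning**

Target 17 is traced back to its ring B dimethyl ether 16 by cutting the two O–CH3 bonds. The methyl ethers come with the commercial ring B phenol 6 and protect the oxidation-prone resorcinol through every basic and thermal step. The forward reaction is a Lewis-acid ether cleavage that must leave the diaryl ether alone, which it does because that oxygen carries no sp3 carbon.

Compound 16 is traced back to the macrocyclic salicylate 14, through the acid 15, by restoring a carboxyl group at ring A C2. This ester is what activates the two-carbon partner in the ring A construction and fixes its orientation. Its removal is cheap, because C2 lies ortho to the C1 hydroxyl and para to the C5 ether oxygen, which is the arrangement that makes protodecarboxylation easy.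

The macrocycle 14 is opened at the aryl–alkyl bond C4'–CH2 to give the seco compound 12, with a bromide on ring B and a terminal alkene on the chain. This bond is chosen because C4' is flanked only by hydrogens, and because both handles are inert to everything that precedes the ring closure. Cutting at the ether instead would put the closure at the most hindered position of the molecule. The forward reaction is an anti-Markovnikov hydroboration followed by a palladium-catalysed alkyl–aryl coupling at high dilution.

Ring A of 12 is cut at C3–C4 and C1–C2, giving the aryloxy-substituted vinylketene acetal 9 and the ynoate 5. This one disconnection delivers the all-meta pattern of ring A with the ether and the chain already attached. The forward reaction has to be a regioselective [4+2] addition followed by aromatization that expels the ketal substituents at C1 but not the aryloxy group at C5.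

Diene 9 is traced back to the enoate 8 by γ-deprotonation and O-silylation, and 8 to the phenol 6 and methyl but-2-ynoate 7 by cutting the vinyl C–O bond. The hindered phenol thus enters by conjugate addition to an unhindered sp carbon, and the diaryl ether oxygen is never formed by an arylation.

Ynoate 5 is cut at the bond between the ester carbon and the alkyne, which leads to the terminal alkyne 4 and a chloroformate. Alkyne 4 comes from its silyl derivative 3, and 3 from the propargylic alkylation of the silylpropyne 1 with the bromoalkene 2. A three-carbon propargyl unit is needed here: eleven carbons from 2, three from 1 and the carboxyl carbon make the fifteen-carbon ynoate, whose C4–C15 segment becomes the twelve-carbon bridge. A two-carbon acetylide would leave the bridge one carbon short.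

**Alternatives that were turned down**

Alternative 1: The ether bond O–C1' is cut and ring B is taken back to a cyclohexane-1,3-dione, giving the diazodione A1 with the ring A phenol at the far end of the chain. In the forward step a catalytically generated metal carbenoid at the diazo carbon inserts into the phenolic O–H and should give the macrocyclic 2-aryloxycyclohexane-1,3-dione A2, closing the 20-membered ring at the same time.
- For it: O–H insertion does not suffer from the steric problem of the ether, the dione supplies both ring B oxygens, and one step makes both the ether and the macrocycle. On this count of bonds per step it is stronger than the chosen route.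
- Against it: the carbenoid of a cyclic 2-diazo-1,3-dione has unimolecular escape routes that dilution does not suppress, namely Wolff ring contraction, C–H insertion into the chain and attack on the electron-rich ring A. A2 then still needs dehydrogenation of the dione to the resorcinol and cleavage of the ring A methyl ether. A1 itself needs a long linear synthesis ending in a diazo transfer.
- Comparison: the chosen route keeps ring B aromatic throughout, takes it from a commercial phenol, and places the ring closure on a well-tried sp3–sp2 coupling instead of on a carbenoid reaching across twelve methylenes.

Alternative 2: Ring A and the macrocycle are cut together, leading to the cyclobutenone A3, tethered by twelve methylenes to a ring B aryl silylethynyl ether. On heating, A3 should open to a vinylketene, add the ynol ether in a [2+2] sense, reopen and electrocyclize (Danheiser benzannulation), giving the macrocyclic phenol A4 with a trimethylsilyl group at C6.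
- For it: ring A, its hydroxyl, its regiochemistry and the 20-membered ring arise in a single metal-free operation, and the ether oxygen again enters without an arylation. After the precursor is in hand it is shorter than the chosen route.
- Against it: the first bond-forming event, the ketene–alkyne [2+2], must occur across the whole tether, while the vinylketene is short-lived and dimerizes or finds intermolecular partners at any practical concentration. An aryl ynol ether with two ortho methoxy groups is hard to make and unlikely to survive the temperatures needed. A4 still needs protodesilylation and ether cleavage. A3 carries two fragile termini through a long linear sequence.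
- Comparison: the chosen route gives up the single-step elegance but makes ring A in an intermolecular reaction, where one partner can be used in excess, and closes the ring in a separate step that can be optimized on its own.

Alternative 3: The ring B hydroxyls are traced back to formyl groups, giving the macrocyclic dialdehyde A5. The forward key step is a double Baeyer–Villiger (Dakin-type) oxidation with a peracid, followed by methanolysis of the formates, which should give the ring B diol A6 with ring A as its methyl ether.
- For it: the two ortho formyl groups make C1' a good site for nucleophilic aromatic substitution, so the hindered ether, and possibly the macrocycle, can be made by a dependable phenoxide displacement. On reliability of the ether bond this is stronger than a thermal cycloaddition.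
- Against it: the key step forms no skeletal bond and closes no ring. It needs two aryl migrations on a ring without a free ortho or para hydroxyl, so hydride migration to the acids competes. The peracid meets an electron-rich ring A and a product, A6, that is itself oxidation-sensitive. A6 still needs demethylation, and the formyl groups are installed only to be destroyed.
- Comparison: the chosen route carries the ring B oxygens from the first step, needs no late oxidation of an electron-rich macrocycle, and sets the ring A pattern in the same step that attaches the ether.

Key step: step 6

Assumption: the C1=C2 geometry of ketene acetal 9 is written as 1E for definiteness. It has no bearing on the outcome, because C1 ends as an sp2 ring carbon, and a 1Z isomer or a mixture would be used in the same way.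

**Route**

Step 1
Reactants: 1 1-(trimethylsilyl)propyne; 2 11-bromoundec-1-ene
Product: 3 trimethyl(tetradec-13-en-1-yn-1-yl)silane
Conditions: n-BuLi, THF, −78 → −20 °C; then 2, −78 °C → rt
Reagents that add atoms: none
Why: Propargylic lithiation of 1 and SN2 alkylation by the primary bromide; the silyl group blocks the acetylenic terminus and should steer alkylation to the sp3 carbon, any minor allenylsilane being removed after step 2, and the terminal alkene of 2 is inert.

Step 2
Reactants: 3 trimethyl(tetradec-13-en-1-yn-1-yl)silane
Product: 4 tetradec-13-en-1-yne
Conditions: K2CO3 (cat.), MeOH, rt
Reagents that add atoms: none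
Why: Methoxide-mediated protodesilylation of an alkynylsilane; the alkene is untouched.

Step 3
Reactants: 4 tetradec-13-en-1-yne
Product: 5 methyl pentadec-14-en-2-ynoate
Conditions: n-BuLi, THF, −78 °C; ClCO2Me, −78 → 0 °C
Reagents that add atoms: methyl chloroformate, COC(=O)Cl
Why: Deprotonation of the terminal alkyne and C-acylation of the lithium acetylide with a chloroformate, the standard alkoxycarbonylation to an alk-2-ynoate.

Step 4
Reactants: 6 4-bromo-2,6-dimethoxyphenol; 7 methyl but-2-ynoate
Product: 8 methyl (2E)-3-(4-bromo-2,6-dimethoxyphenoxy)but-2-enoate
Conditions: K2CO3 (cat.), DMF, 80 °C
Reagents that add atoms: none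
Why: Oxa-Michael addition of the phenoxide to the β-carbon of the ynoate; the linear sp carbon is accessible even to a di-ortho-substituted phenoxide, and equilibration under base should favour the E enol ether. A Z component would do no harm, since both isomers give the same dienolate in step 5.

Step 5
Reactants: 8 methyl (2E)-3-(4-bromo-2,6-dimethoxyphenoxy)but-2-enoate
Product: 9 (1E)-3-(4-bromo-2,6-dimethoxyphenoxy)-1-methoxy-1-(trimethylsilyloxy)buta-1,3-diene
Conditions: LiN(i-Pr)2 (commercial solution), THF, −78 °C; Me3SiCl, −78 °C → rt; pentane, filtration under argon, used crude
Reagents that add atoms: chlorotrimethylsilane, C[Si](C)(C)Cl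
Why: Kinetic γ-deprotonation of the β-aryloxy enoate to the vinylogous ester enolate and O-silylation, the usual preparation of vinylketene O-silyl O-methyl acetals from 3-oxygenated crotonates. Ester deprotonation at −78 °C should be far faster than metalation of ring B next to bromine.

Step 6
Reactants: 9 (1E)-3-(4-bromo-2,6-dimethoxyphenoxy)-1-methoxy-1-(trimethylsilyloxy)buta-1,3-diene (in excess); 5 methyl pentadec-14-en-2-ynoate
Product: 12 methyl 4-(4-bromo-2,6-dimethoxyphenoxy)-6-(dodec-11-en-1-yl)-2-hydroxybenzoate, via cyclohexa-1,4-diene cycloadduct 10 (not isolated), via aryl trimethylsilyl ether 11 (not isolated)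
Conditions: toluene (concentrated), sealed tube, 130 °C; then 1 M HCl, THF, rt
Reagents that add atoms: none
Why: This is a normal-electron-demand Diels–Alder reaction of a vinylketene acetal (a 1,1-dioxygenated 3-oxygenated butadiene) with an acetylenic ester followed by aromatization, the established way to 6-substituted 2,4-dioxygenated benzoates. The addition is concerted but strongly asynchronous: the CH2 terminus of 9 (ring A C4), which carries the largest HOMO coefficient because both the ketene acetal and the 3-aryloxy group push electron density onto it, bonds first to the β-carbon of 5 (C3), and the developing allenolate α-carbon (C2) then closes onto the ketene acetal carbon (C1). Ring A is thus closed by an intermolecular [4+2] addition that forms C3–C4 and C1–C2, the four diene carbons and the two alkyne carbons making the six-membered ring. The primary adduct 10 has one sp3 centre at C1, formed racemic and needing no control, and it is lost at once: 1,4-elimination of methanol across C1 and C4 gives the arene 11, and dilute acid removes the silyl group to leave the hydrogen-bonded phenol 12. The regiochemistry needed (hydroxyl and chain both ortho to the ester, aryloxy para to it) follows from the matched polarization of the two partners and is the orientation expected for this reaction type. Chemoselectivity for the alkyne over the terminal alkene is secured by conjugation with the ester, since an isolated alkene is no dienophile for an electron-rich diene. The direction of aromatization is secured by where the leaving groups sit: methoxide or silanolate can leave from the sp3 ketal carbon C1, whereas the aryloxy group is on the sp2 carbon C5 and cannot be expelled, so the ether survives. The excess of 9 allows for its loss to the methanol that is released.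

Step 7
Reactants: 12 methyl 4-(4-bromo-2,6-dimethoxyphenoxy)-6-(dodec-11-en-1-yl)-2-hydroxybenzoate
Product: 14 macrocyclic methyl salicylate (ring A 1-OH and 2-CO2Me; ring B 2',6'-dimethoxy; C3 joined to C4' by twelve methylenes), via B-alkyl-9-borabicyclo[3.3.1]nonane 13 (not isolated)
Conditions: 9-BBN (2.5 equiv), THF, rt; then slow addition to PdCl2(dppf) (cat.), AsPh3, Cs2CO3, DMF/THF/H2O, 60 °C, ca. 2 mM
Reagents that add atoms: none
Why: Anti-Markovnikov hydroboration of the terminal alkene, then intramolecular B-alkyl Suzuki–Miyaura coupling at high dilution, closes the 20-membered ring at the unhindered C4' bromide. The extra borane allows for reaction with the chelated phenol, whose O–B bond the aqueous base cleaves, and the hindered ester should survive the carbonate.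

Step 8
Reactants: 14 macrocyclic methyl salicylate
Product: 16 macrocyclic phenol (ring A 1-OH and C2–H; ring B 2',6'-dimethoxy), via macrocyclic salicylic acid 15 (not isolated)
Conditions: KOH, H2O/1,4-dioxane, 100 °C; then HCl to pH 1, sealed tube, 120 °C
Reagents that add atoms: none
Why: Saponification of the ester, then protodecarboxylation of the salicylic acid by ipso-protonation at C2, which is activated by the ortho hydroxyl and the para aryloxy group and helped by relief of strain next to the chain. The methyl ethers and the diaryl ether are stable to both media.

Step 9
Reactants: 16 macrocyclic phenol with ring B dimethyl ether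
Product: 17 target: 20-membered diaryl ether cyclophane with ring A 1-OH and ring B 2',6'-di-OH
Conditions: BBr3 (excess), CH2Cl2, −78 °C → rt; then H2O, 0 °C
Reagents that add atoms: none
Why: Cleavage of the aryl methyl ethers by BBr3 through bromide attack at the methyl carbon of the boron-complexed ether. The diaryl ether oxygen bears no sp3 carbon and stays, and the free triol is exposed only in this last acidic step.

**Compound list**

1 | 1-(trimethylsilyl)propyne | CC#C[Si](C)(C)C | starting material
2 | 11-bromoundec-1-ene | C=CCCCCCCCCCBr | starting material
3 | trimethyl(tetradec-13-en-1-yn-1-yl)silane | C[Si](C)(C)C#CCCCCCCCCCCC=C | intermediate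
4 | tetradec-13-en-1-yne | C#CCCCCCCCCCCC=C | intermediate
5 | methyl pentadec-14-en-2-ynoate | COC(=O)C#CCCCCCCCCCCC=C | intermediate
6 | 4-bromo-2,6-dimethoxyphenol | Oc1c(OC)cc(Br)cc1OC | starting material
7 | methyl but-2-ynoate | CC#CC(=O)OC | starting material
8 | methyl (2E)-3-(4-bromo-2,6-dimethoxyphenoxy)but-2-enoate | C/C(Oc1c(OC)cc(Br)cc1OC)=C\C(=O)OC | intermediate
9 | (1E)-3-(4-bromo-2,6-dimethoxyphenoxy)-1-methoxy-1-(trimethylsilyloxy)buta-1,3-diene | C=C(Oc1c(OC)cc(Br)cc1OC)/C=C(\OC)O[Si](C)(C)C | intermediate
10 | methyl 4-(4-bromo-2,6-dimethoxyphenoxy)-2-(dodec-11-en-1-yl)-6-methoxy-6-(trimethylsilyloxy)cyclohexa-1,4-diene-1-carboxylate (racemic at C6) | COC(=O)C1=C(CCCCCCCCCCC=C)CC(Oc2c(OC)cc(Br)cc2OC)=CC1(OC)O[Si](C)(C)C | intermediate (not isolated)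
11 | methyl 4-(4-bromo-2,6-dimethoxyphenoxy)-6-(dodec-11-en-1-yl)-2-(trimethylsilyloxy)benzoate | COC(=O)c1c(O[Si](C)(C)C)cc(Oc2c(OC)cc(Br)cc2OC)cc1CCCCCCCCCCC=C | intermediate (not isolated)
12 | methyl 4-(4-bromo-2,6-dimethoxyphenoxy)-6-(dodec-11-en-1-yl)-2-hydroxybenzoate | COC(=O)c1c(O)cc(Oc2c(OC)cc(Br)cc2OC)cc1CCCCCCCCCCC=C | intermediate
13 | methyl 6-[12-(9-borabicyclo[3.3.1]nonan-9-yl)dodecyl]-4-(4-bromo-2,6-dimethoxyphenoxy)-2-hydroxybenzoate | COC(=O)c1c(O)cc(Oc2c(OC)cc(Br)cc2OC)cc1CCCCCCCCCCCCB1C2CCCC1CCC2 | intermediate (not isolated)
14 | macrocyclic methyl salicylate: ring A 1-OH and 2-CO2Me, ring B 2',6'-dimethoxy, C3 joined to C4' by (CH2)12, C5 joined to C1' by O | COC(=O)c1c(O)cc2cc1CCCCCCCCCCCCc1cc(OC)c(O2)c(OC)c1 | intermediate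
15 | macrocyclic salicylic acid: as 14 with CO2H at ring A C2 | OC(=O)c1c(O)cc2cc1CCCCCCCCCCCCc1cc(OC)c(O2)c(OC)c1 | intermediate (not isolated)
16 | macrocyclic phenol: ring A 1-OH and C2–H, ring B 2',6'-dimethoxy | Oc1cc2cc(c1)CCCCCCCCCCCCc1cc(OC)c(O2)c(OC)c1 | intermediate
17 | target: 20-membered diaryl ether cyclophane, ring A 1-OH, ring B 2',6'-di-OH, twelve methylenes from C3 to C4' | Oc1cc2cc(c1)Oc1c(O)cc(cc1O)CCCCCCCCCCCC2 | target

**Step count and risk**

Total step count: 9. Longest linear sequence: 7 steps (steps 1, 2, 3, 6, 7, 8, 9); the diene branch (steps 4 and 5) joins at step 6.

Step 6 (key step). The most likely failure is decay of diene 9 before it has added to the ynoate. A β-alkyl alk-2-ynoate is a sluggish dienophile, the 3-aryloxy group donates less than an alkoxy or silyloxy group, and at the temperature needed the ketene acetal can undergo O-to-C silyl migration or be protonated by the liberated methanol or by traces of water. The fallback raises the reactivity of the two-carbon partner; it sets out from 4 (with 9) and comes back at 12. Alkyne 4 would be deprotonated with n-BuLi and formylated with DMF (buffered aqueous KH2PO4 quench) to pentadec-14-en-2-ynal F1. This much better dienophile should add 9 in toluene near room temperature, without Lewis acid so that the carbonyl group is not drawn into a hetero-Diels–Alder reaction. Loss of methanol and acidic desilylation should then give 4-(4-bromo-2,6-dimethoxyphenoxy)-6-(dodec-11-en-1-yl)-2-hydroxybenzaldehyde F2. Chlorite oxidation (NaClO2, NaH2PO4, 2-methylbut-2-ene, t-BuOH/H2O) to 4-(4-bromo-2,6-dimethoxyphenoxy)-6-(dodec-11-en-1-yl)-2-hydroxybenzoic acid F3 and esterification with Me3SiCHN2 in MeOH/toluene return to 12.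

Step 7. Intermolecular coupling to oligomers may compete with ring closure. In addition, oxidative addition into the electron-rich bromide is slow, which gives the alkylborane time for protodeboronation and the alkylpalladium time for β-hydride elimination. The fallback closes the ring by olefin metathesis; it sets out from 12 and comes back at 14. Suzuki–Miyaura vinylation of the bromide with K[CH2=CHBF3] (PdCl2(dppf), Cs2CO3, THF/H2O, 80 °C) would give methyl 6-(dodec-11-en-1-yl)-4-(4-ethenyl-2,6-dimethoxyphenoxy)-2-hydroxybenzoate F4. Ring-closing metathesis with the second-generation Grubbs catalyst RuCl2(=CHPh)(H2IMes)(PCy3) in refluxing CH2Cl2 at high dilution would give the macrocyclic alkene F5, whose ten methylenes and CH=CH make up the same twelve-carbon bridge. Hydrogenation (H2, Pd/C, EtOAc) would then deliver 14.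

Step 8. Hydroxide attack at the ester carbonyl may stall, because the carbonyl is flanked on both sides and the neighbouring phenoxide repels the nucleophile. The decarboxylation may also stop short at the temperature chosen. The fallback changes both mechanisms; it sets out from 14 and comes back at 16. The methyl ester would be cleaved by iodide attack at the unhindered O-methyl carbon (LiI, pyridine, reflux), giving 15, this time isolated. Protodecarboxylation would then be effected with Ag2CO3 (cat.) and AcOH in DMSO at 120 °C, conditions suited to ortho-substituted benzoic acids. This fallback makes no compound outside the list (F0).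

Step 4. Conjugate addition of the di-ortho-substituted phenoxide to a β-methyl ynoate may be slow enough for base-induced isomerization and oligomerization of 7 to take over. The fallback forms the same vinyl C–O bond by addition–elimination; it sets out from 6 and comes back at 8. Phenol 6 would be treated with commercial methyl 3-chlorobut-2-enoate and K2CO3 in DMF at 60 °C, chloride being displaced from the β-carbon. This fallback makes no compound outside the list (F0).

**Further compounds**

F1 | step 6 | pentadec-14-en-2-ynal | O=CC#CCCCCCCCCCCC=C
F2 | step 6 | 4-(4-bromo-2,6-dimethoxyphenoxy)-6-(dodec-11-en-1-yl)-2-hydroxybenzaldehyde | O=Cc1c(O)cc(Oc2c(OC)cc(Br)cc2OC)cc1CCCCCCCCCCC=C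
F3 | step 6 | 4-(4-bromo-2,6-dimethoxyphenoxy)-6-(dodec-11-en-1-yl)-2-hydroxybenzoic acid | OC(=O)c1c(O)cc(Oc2c(OC)cc(Br)cc2OC)cc1CCCCCCCCCCC=C
F4 | step 7 | methyl 6-(dodec-11-en-1-yl)-4-(4-ethenyl-2,6-dimethoxyphenoxy)-2-hydroxybenzoate | COC(=O)c1c(O)cc(Oc2c(OC)cc(C=C)cc2OC)cc1CCCCCCCCCCC=C
F5 | step 7 | macrocyclic alkene: as 14 with CH=CH next to ring B C4' (E drawn; either geometry is hydrogenated to 14) | COC(=O)c1c(O)cc2cc1CCCCCCCCCC/C=C/c1cc(OC)c(O2)c(OC)c1
F0 | step 8 | none | none
F0 | step 4 | none | none
A1 | alternative 1 | 2-diazo-5-[12-(3-hydroxy-5-methoxyphenyl)dodecyl]cyclohexane-1,3-dione | COc1cc(O)cc(c1)CCCCCCCCCCCCC1CC(=O)C(=[N+]=[N-])C(=O)C1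
A2 | alternative 1 | macrocyclic 2-aryloxycyclohexane-1,3-dione, enol form, ring A methyl ether (the one sp3 ring centre racemic and fluxional) | COc1cc2cc(c1)OC1=C(O)CC(CC1=O)CCCCCCCCCCCC2
A3 | alternative 2 | 3-{12-[3,5-dimethoxy-4-(2-trimethylsilylethynyloxy)phenyl]dodecyl}cyclobut-2-en-1-one | O=C1C=C(CCCCCCCCCCCCc2cc(OC)c(OC#C[Si](C)(C)C)c(OC)c2)C1
A4 | alternative 2 | macrocyclic diaryl ether with free ring A phenol, trimethylsilyl at C6 and ring B dimethyl ether | Oc1cc2cc(Oc3c(OC)cc(cc3OC)CCCCCCCCCCCC2)c1[Si](C)(C)C
A5 | alternative 3 | macrocyclic 2-aryloxyisophthalaldehyde (formyl at C2' and C6'), ring A methyl ether | COc1cc2cc(c1)Oc1c(C=O)cc(cc1C=O)CCCCCCCCCCCC2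
A6 | alternative 3 | macrocyclic ring B diol, ring A methyl ether | COc1cc2cc(c1)Oc1c(O)cc(cc1O)CCCCCCCCCCCC2
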